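| flask | substrate | solid reagent | temperature | remark | time |
|---|---|---|---|---|---|
| dawn | 0.070 M | 1.8 equiv | 2 °C | run made earlier |  |
| autumn | 0.11 M | 1.8 equiv | 19 °C | run made earlier |  |
| winter | 0.050 M | 0.90 equiv | 2 °C | run made earlier |  |
| Tuesday's | 0.050 M | 1.80 equiv | 25 °C |  | 4.0 d |
| Monday's | 0.050 M | 1.80 equiv |  | at 25 °C until 30 h, from then on at −5 °C | 4.0 d |
| Friday's | 0.050 M | 1.80 equiv | −5 °C |  | 4.0 d |
| Thursday's | 0.050 M | 1.80 equiv | 10 °C |  | 4.0 d |

| run | time / d | target / % |
|---|---|---|
| dawn | 0.833 | 4.1 |
| dawn | 2.50 | 17.7 |
| dawn | 4.00 | 25.5 |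
| dawn | 6.00 | 30.2 |
| dawn | 10.0 | 33.7 |
| dawn | 12.0 | 33.4 |
| dawn | 15.0 | 34.1 |
| autumn | 0.417 | 3.1 |
| autumn | 0.625 | 5.0 |
| autumn | 0.833 | 6.8 |
| autumn | 1.25 | 11.2 |
| autumn | 2.08 | 18.0 |
| autumn | 3.00 | 22.9 |
| autumn | 5.00 | 26.2 |
| winter | 1.25 | 9.2 |
| winter | 4.00 | 27.0 |
| winter | 6.00 | 30.7 |
| winter | 10.0 | 32.1 |
| winter | 15.0 | 32.8 |

(readings scatter by 0.5 percentage points)

- as a solid, counted per litre of solution: solid reagent
- what was read earlier has a scatter of 0.5 percentage points, one standard deviation
- at the start none of the solid reagent is in solution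
- a reading or a percentage of target counts all its forms, free or not

- the flask with the highest amount of target, in percent of the substrate charged ("all alike" if they lie within 1.5 percentage points) (Tuesday's / Monday's / Friday's / Thursday's / all alike)
- final target, as a percentage of the substrate charged, in Tuesday's
- final target, as a percentage of the substrate charged, in Monday's
- final target, as a percentage of the substrate charged, in Friday's
- final target, as a percentage of the substrate charged, in Thursday's

- Reckon with f, the fraction of the plateau still to come, and not with the target made, since a first-order approach makes ln f a straight line in time.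
- At the start none of the solid reagent is in solution, and the dawn run reads 4.1% of target after 0.833 d.
- In the middle, the last reading at 2 °C is 34.1% in the dawn run with 1.8 equiv and 32.8% in the winter run with 0.90 equiv, so this reckoning takes the dissolved reagent as steady and the approach as pseudo-first-order.
- The dawn run at 2 °C then loses f at 0.410 /d. The autumn run at 19 °C, with its last reading standing in for the plateau, loses it at 0.865 /d.
- Run back to the start, where the whole plateau is still to come, the dawn line gives a lag of 0.716 d and the autumn line one of 0.605 d; this reckoning carries the dawn lag unchanged into the cold.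
- Taking ln of the rate as straight in temperature gives the cold clock, the daily loss of ln f at −5 °C: 0.302 /d.
- At the end of Friday's, this reckoning leaves f = 37.1% after 4.0 d. On the dawn plateau that is 21.4% of target, which is less than the forecast's figure.
- The forecast names Monday's as highest, with 25% for Tuesday's, 30% for Monday's, 25% for Friday's and 28.5% for Thursday's. It puts Friday's at “about 70% of the way”.
- The flasks give 26.8% for Tuesday's, 23.7% for Monday's, 19.2% for Friday's and 30.3% for Thursday's, so the highest is Thursday's.

    substrate + target → side product (k = 0.00120 /M/s, Ea = 48.0 kJ/mol)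
    substrate + target ⇌ idle adduct, settled at all times (K = 460 /M, ΔH = −30.0 kJ/mol)
    solid reagent ⇌ partner, rate k3*(cs3 - [partner]) while solid is left; crystals form when [partner] > cs3 (solubility = 24.0 mM, k = 1.40 × 10⁻⁵ /s)
    substrate + partner → second isomer (k = 4.60 × 10⁻⁵ /M/s, Ea = 78.0 kJ/mol)
    substrate + partner → target (k = 6.60 × 10⁻⁴ /M/s, Ea = 58.0 kJ/mol)
    substrate + partner → isomer of the product (k = 7.00 × 10⁻⁴ /M/s, Ea = 69.0 kJ/mol)
    (constants at 25 °C)

- Friday's holds 49% of its substrate free at 4.00 d, and left until 40.0 d its target stands at 37.3%; against that value, f at 4.0 d is 48.6%, more than the 37.1% from 0.302 /d. In Friday's the conversion into isomer of the product has half of its turnover behind it at 2.04 d, out of 4.0 d, so that step is spread across the whole run.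
- For the neighbour, the flask of Friday's left until 25 h, the clock and lag give f = 90.6%, which on the 37.3% that Friday's reaches at 40.0 d means 3.51% of target. The computed flask holds 3.87%.

The data are calculated with constants of no real substance; the scatter is artificial.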